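**Plan**

- Retrosynthesis: the aryl MOM (methoxymethyl) ether and the second carbonyl oxygen are removed first, leading back to a deoxybenzoin. The C6–C(acyl) and C7–O bonds of ring A are then cut together, giving a C6–C7 aryne and an arylacetic acid.
- Enabling feature: C6 (acyl) and C7 (hydroxyl) are adjacent and are the last two positions of the hexasubstituted ring A, lying between the C5 methoxy and the C8 prenyl group. They map onto the two carbons of an aryne, and the C5 methoxy group steers the addition.
- The aryne precursor (C6–SiMe3, C7–OTf) goes back to an ortho-bromophenol. The pyran ring is cut at C4–C4a and O1–C2 (prenal annulation), then C6–Br, then C8–prenyl (directed metalation).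
- Forward: ring A is bought as 5-methoxyresorcinol. The prenyl group, the bromine and then the pyran ring are added; the silyl triflate is made; the arylacetyl chain is joined by aryne insertion, oxidised to the diketone and unmasked.
- Stereochemistry: the target has no stereocentre and no stereogenic double bond; the chromene alkene is cis by ring constraint.

Key step: step 8

Remark: chromene numbering (O1, C2, C3, C4, C4a, C5–C8, C8a) is used for the bicyclic compounds throughout.

**Route**

Step 1
Reactants: 1 5-methoxyresorcinol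
Product: 2 1-methoxy-3,5-bis(methoxymethoxy)benzene
Conditions: MOMCl, i-Pr2NEt, CH2Cl2, 0 °C to rt
Reagents that add atoms: chloromethyl methyl ether, COCCl
Why: Double O-alkylation of the phenols (Williamson-type acetal ether formation) should proceed cleanly under amine base and installs the two chelating groups that direct the next metalation.

Step 2
Reactants: 2 1-methoxy-3,5-bis(methoxymethoxy)benzene; 3 prenyl bromide
Product: 6 5-methoxy-1,3-bis(methoxymethoxy)-2-(3-methylbut-2-en-1-yl)benzene, via aryllithium 4 (not isolated), via arylcopper 5 (not isolated)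
Conditions: n-BuLi, THF, 0 °C; CuI, −40 °C; then 3, −40 °C to rt
Reagents that add atoms: none
Why: Directed ortho-metalation is expected at the carbon flanked by both MOM ethers, and the derived arylcopper should be allylated by prenyl bromide at its primary carbon (SN2-type coupling), a standard C-prenylation of protected resorcinols.

Step 3
Reactants: 6 5-methoxy-1,3-bis(methoxymethoxy)-2-(3-methylbut-2-en-1-yl)benzene
Product: 7 2-bromo-1-methoxy-3,5-bis(methoxymethoxy)-4-(3-methylbut-2-en-1-yl)benzene
Conditions: NBS (1.0 equiv), MeCN, 0 °C, dark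
Reagents that add atoms: N-bromosuccinimide, O=C1CCC(=O)N1Br
Why: Electrophilic aromatic bromination should favour the trioxygenated ring over the trisubstituted alkene, the two open ring positions are equivalent by symmetry, and no free phenol is present to trigger bromoetherification.

Step 4
Reactants: 7 2-bromo-1-methoxy-3,5-bis(methoxymethoxy)-4-(3-methylbut-2-en-1-yl)benzene
Product: 8 4-bromo-5-methoxy-2-(3-methylbut-2-en-1-yl)benzene-1,3-diol
Conditions: HCl (cat.), MeOH, rt
Reagents that add atoms: none
Why: Acid-catalysed transacetalisation to methanol removes both MOM groups, and with only catalytic acid at room temperature the ortho-prenyl phenol should not cyclise to a chroman.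

Step 5
Reactants: 8 4-bromo-5-methoxy-2-(3-methylbut-2-en-1-yl)benzene-1,3-diol; 9 3-methylbut-2-enal (prenal)
Product: 11 6-bromo-5-methoxy-2,2-dimethyl-8-(3-methylbut-2-en-1-yl)-2H-chromen-7-ol, via quinone methide 10 (not isolated)
Conditions: ethylenediammonium diacetate (cat.), toluene, 110 °C
Reagents that add atoms: none
Why: Knoevenagel-type condensation of prenal at the only unsubstituted ring carbon gives an ortho-quinone methide that closes by oxa-6π electrocyclisation onto the neighbouring phenol oxygen, and the bromine blocks the other site so only one chromene can form.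

Step 6
Reactants: 11 6-bromo-5-methoxy-2,2-dimethyl-8-(3-methylbut-2-en-1-yl)-2H-chromen-7-ol
Product: 15 5-methoxy-2,2-dimethyl-8-(3-methylbut-2-en-1-yl)-6-(trimethylsilyl)-2H-chromen-7-yl trifluoromethanesulfonate, via silyl ether 12 (not isolated), via aryllithium 13 (not isolated), via lithium phenoxide 14 (not isolated)
Conditions: (Me3Si)2NH, THF, 65 °C, then evaporate; n-BuLi, THF, −100 to −78 °C; Tf2O, −100 °C to rt
Reagents that add atoms: hexamethyldisilazane, C[Si](C)(C)N[Si](C)(C)C; trifluoromethanesulfonic anhydride, O=S(=O)(OS(=O)(=O)C(F)(F)F)C(F)(F)F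
Why: O-Silylation, bromine–lithium exchange, retro-Brook 1,3-shift of silicon from oxygen to carbon and triflation of the resulting phenoxide is the standard one-flask route from ortho-bromophenols to ortho-silylaryl triflates, and exchange at −100 °C should outrun deprotonation at the allylic positions.

Step 7
Reactants: 16 4-hydroxyphenylacetic acid
Product: 18 2-[4-(methoxymethoxy)phenyl]acetic acid, via MOM ester 17 (not isolated)
Conditions: MOMCl, i-Pr2NEt, CH2Cl2, 0 °C to rt; then LiOH, THF/H2O, rt; cold 1 M HCl to pH 4
Reagents that add atoms: chloromethyl methyl ether, COCCl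
Why: Exhaustive O-alkylation followed by saponification of the labile MOM ester leaves the aryl MOM ether, masking the phenol that would otherwise add to the aryne.

Step 8
Reactants: 15 5-methoxy-2,2-dimethyl-8-(3-methylbut-2-en-1-yl)-6-(trimethylsilyl)-2H-chromen-7-yl trifluoromethanesulfonate; 18 2-[4-(methoxymethoxy)phenyl]acetic acid
Product: 20 1-[7-hydroxy-5-methoxy-2,2-dimethyl-8-(3-methylbut-2-en-1-yl)-2H-chromen-6-yl]-2-[4-(methoxymethoxy)phenyl]ethan-1-one, via aryne 19 (not isolated)
Conditions: CsF, THF, 125 °C, sealed tube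
Reagents that add atoms: none
Why: Fluoride attacks silicon and triflate leaves, giving the C6–C7 aryne 19; the carboxylate of 18 adds through oxygen at C7, and the C6 aryl anion, held beside the new aryl ester, attacks its carbonyl through a four-membered transition state whose collapse moves the acyl group from oxygen to carbon and frees the C7 phenoxide. The closest known reaction type is the fluoride-induced insertion of arynes into the acyl–oxygen bond of carboxylic acids to give ortho-hydroxyaryl ketones, an aryne-triggered anionic Fries-type shift. No ring closes and no stereocentre is formed. Regioselectivity is required and should come from the C5 methoxy group, whose inductive pull distorts the aryne so that the nucleophile enters at the remote carbon C7 and the charge develops at C6 next to the methoxy oxygen; the weakly donating C8 alkyl group should not override this. Acyl transfer is favoured over protonation of the aryl anion by the aprotic medium and high temperature, and the near-neutral fluoride conditions should spare both alkenes, the aryl MOM ether and the benzylic methylene.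

Step 9
Reactants: 20 1-[7-hydroxy-5-methoxy-2,2-dimethyl-8-(3-methylbut-2-en-1-yl)-2H-chromen-6-yl]-2-[4-(methoxymethoxy)phenyl]ethan-1-one
Product: 21 1-[7-hydroxy-5-methoxy-2,2-dimethyl-8-(3-methylbut-2-en-1-yl)-2H-chromen-6-yl]-2-[4-(methoxymethoxy)phenyl]ethane-1,2-dione
Conditions: DABCO (cat.), air, DMF, 90 °C
Reagents that add atoms: dioxygen (air), O=O
Why: Amine-catalysed autoxidation of the doubly activated methylene, in which the enolate traps O2 to an α-hydroperoxide that loses water by Kornblum–DeLaMare-type elimination, is a known conversion of deoxybenzoins into benzils and should leave the isolated alkenes alone.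

Step 10
Reactants: 21 1-[7-hydroxy-5-methoxy-2,2-dimethyl-8-(3-methylbut-2-en-1-yl)-2H-chromen-6-yl]-2-[4-(methoxymethoxy)phenyl]ethane-1,2-dione
Product: 22 derrisdione A
Conditions: HCl (3 M aq.), MeOH, 40 °C
Reagents that add atoms: none
Why: Mild acid-catalysed cleavage of the aryl MOM acetal should free the phenol, while the C7 hydroxyl is hydrogen-bonded to the C6 carbonyl and is therefore slow to add to the prenyl alkene.

**Compound list**

1 | 5-methoxyresorcinol | COc1cc(O)cc(O)c1 | starting material
2 | 1-methoxy-3,5-bis(methoxymethoxy)benzene | COCOc1cc(OC)cc(OCOC)c1 | intermediate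
3 | prenyl bromide (1-bromo-3-methylbut-2-ene) | CC(C)=CCBr | starting material
4 | [4-methoxy-2,6-bis(methoxymethoxy)phenyl]lithium | COCOc1cc(OC)cc(OCOC)c1[Li] | intermediate
5 | [4-methoxy-2,6-bis(methoxymethoxy)phenyl]copper | COCOc1cc(OC)cc(OCOC)c1[Cu] | intermediate
6 | 5-methoxy-1,3-bis(methoxymethoxy)-2-(3-methylbut-2-en-1-yl)benzene | COCOc1cc(OC)cc(OCOC)c1CC=C(C)C | intermediate
7 | 2-bromo-1-methoxy-3,5-bis(methoxymethoxy)-4-(3-methylbut-2-en-1-yl)benzene | COCOc1cc(OC)c(Br)c(OCOC)c1CC=C(C)C | intermediate
8 | 4-bromo-5-methoxy-2-(3-methylbut-2-en-1-yl)benzene-1,3-diol | COc1cc(O)c(CC=C(C)C)c(O)c1Br | intermediate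
9 | 3-methylbut-2-enal (prenal) | CC(C)=CC=O | starting material
10 | (6Z)-4-bromo-3-hydroxy-5-methoxy-2-(3-methylbut-2-en-1-yl)-6-(3-methylbut-2-en-1-ylidene)cyclohexa-2,4-dien-1-one (ortho-quinone methide) | COC1=C(Br)C(O)=C(CC=C(C)C)C(=O)/C1=C\C=C(C)C | intermediate
11 | 6-bromo-5-methoxy-2,2-dimethyl-8-(3-methylbut-2-en-1-yl)-2H-chromen-7-ol | COc1c(Br)c(O)c(CC=C(C)C)c2c1C=CC(C)(C)O2 | intermediate
12 | {[6-bromo-5-methoxy-2,2-dimethyl-8-(3-methylbut-2-en-1-yl)-2H-chromen-7-yl]oxy}trimethylsilane | COc1c(Br)c(O[Si](C)(C)C)c(CC=C(C)C)c2c1C=CC(C)(C)O2 | intermediate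
13 | {5-methoxy-2,2-dimethyl-8-(3-methylbut-2-en-1-yl)-7-[(trimethylsilyl)oxy]-2H-chromen-6-yl}lithium | COc1c([Li])c(O[Si](C)(C)C)c(CC=C(C)C)c2c1C=CC(C)(C)O2 | intermediate
14 | lithium 5-methoxy-2,2-dimethyl-8-(3-methylbut-2-en-1-yl)-6-(trimethylsilyl)-2H-chromen-7-olate | COc1c([Si](C)(C)C)c(O[Li])c(CC=C(C)C)c2c1C=CC(C)(C)O2 | intermediate
15 | 5-methoxy-2,2-dimethyl-8-(3-methylbut-2-en-1-yl)-6-(trimethylsilyl)-2H-chromen-7-yl trifluoromethanesulfonate | COc1c([Si](C)(C)C)c(OS(=O)(=O)C(F)(F)F)c(CC=C(C)C)c2c1C=CC(C)(C)O2 | intermediate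
16 | 4-hydroxyphenylacetic acid | O=C(O)Cc1ccc(O)cc1 | starting material
17 | methoxymethyl 2-[4-(methoxymethoxy)phenyl]acetate | COCOC(=O)Cc1ccc(OCOC)cc1 | intermediate
18 | 2-[4-(methoxymethoxy)phenyl]acetic acid | O=C(O)Cc1ccc(OCOC)cc1 | intermediate
19 | 6,7-didehydro-5-methoxy-2,2-dimethyl-8-(3-methylbut-2-en-1-yl)-2H-chromene (C6–C7 aryne) | COC1=C2C=CC(C)(C)OC2=C(CC=C(C)C)C#C1 | intermediate
20 | 1-[7-hydroxy-5-methoxy-2,2-dimethyl-8-(3-methylbut-2-en-1-yl)-2H-chromen-6-yl]-2-[4-(methoxymethoxy)phenyl]ethan-1-one | COc1c(C(=O)Cc2ccc(OCOC)cc2)c(O)c(CC=C(C)C)c2c1C=CC(C)(C)O2 | intermediate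
21 | 1-[7-hydroxy-5-methoxy-2,2-dimethyl-8-(3-methylbut-2-en-1-yl)-2H-chromen-6-yl]-2-[4-(methoxymethoxy)phenyl]ethane-1,2-dione | COc1c(C(=O)C(=O)c2ccc(OCOC)cc2)c(O)c(CC=C(C)C)c2c1C=CC(C)(C)O2 | intermediate
22 | derrisdione A, 1-[7-hydroxy-5-methoxy-2,2-dimethyl-8-(3-methylbut-2-en-1-yl)-2H-chromen-6-yl]-2-(4-hydroxyphenyl)ethane-1,2-dione | COc1c2c(c(CC=C(C)C)c(O)c1C(=O)C(=O)c1ccc(O)cc1)OC(C)(C)C=C2 | target

**Summary**

Total step count: 10. Longest linear sequence: 9 steps (steps 1–6, 8, 9, 10 from 5-methoxyresorcinol); step 7 is a one-step side branch.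

**Steps most likely to fail**

1. Step 8 (aryne insertion). The aryl anion formed after carboxylate addition may be protonated before it reaches the ester carbonyl, stopping at O-arylation. Aryne generation from the doubly flanked silane may be slow. The carboxylate may also add in part at the wrong aryne carbon.
Fallback, from 11 and 18, returning at 20: the bromophenol 11 is esterified with acid 18 (DCC, DMAP, CH2Cl2) to give 6-bromo-5-methoxy-2,2-dimethyl-8-(3-methylbut-2-en-1-yl)-2H-chromen-7-yl 2-[4-(methoxymethoxy)phenyl]acetate F1. Bromine–lithium exchange with t-BuLi in THF at −100 °C then generates the C6-lithiated ester F2. This should undergo the same 1,3 oxygen-to-carbon acyl shift (anionic Fries-type rearrangement) without any aryne, giving deoxybenzoin 20 after work-up.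

2. Step 9 (aerobic oxidation). The hydroperoxide may fragment with carbon–carbon cleavage, the allylic positions may autoxidise, or enolisation may stall because of the chelated phenol.
Fallback, from 20, returning at 21: the dianion of 20 (KN(SiMe3)2, THF, −78 °C) is hydroxylated with 2-(phenylsulfonyl)-3-phenyloxaziridine to give racemic 2-hydroxy-1-[7-hydroxy-5-methoxy-2,2-dimethyl-8-(3-methylbut-2-en-1-yl)-2H-chromen-6-yl]-2-[4-(methoxymethoxy)phenyl]ethan-1-one F3. Its benzylic carbinol is then oxidised with MnO2 in CH2Cl2 to diketone 21, which removes the temporary stereocentre.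

3. Step 3 (ring bromination). Bromonium formation at the prenyl alkene, followed by capture by a neighbouring MOM oxygen, or a second ring bromination, may compete with the desired substitution.
Fallback, from 6, returning at 7: a second directed ortho-metalation (n-BuLi, TMEDA, THF, 0 °C) at the ring carbon between the methoxy and a MOM ether gives [6-methoxy-2,4-bis(methoxymethoxy)-3-(3-methylbut-2-en-1-yl)phenyl]lithium F4. Quenching with 1,2-dibromoethane at −78 °C delivers bromide 7 without any electrophilic bromine source.

**Further compounds**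

F1 | step 8 | 6-bromo-5-methoxy-2,2-dimethyl-8-(3-methylbut-2-en-1-yl)-2H-chromen-7-yl 2-[4-(methoxymethoxy)phenyl]acetate | COc1c(Br)c(OC(=O)Cc2ccc(OCOC)cc2)c(CC=C(C)C)c2c1C=CC(C)(C)O2
F2 | step 8 | [5-methoxy-7-({2-[4-(methoxymethoxy)phenyl]acetyl}oxy)-2,2-dimethyl-8-(3-methylbut-2-en-1-yl)-2H-chromen-6-yl]lithium | COc1c([Li])c(OC(=O)Cc2ccc(OCOC)cc2)c(CC=C(C)C)c2c1C=CC(C)(C)O2
F3 | step 9 | rac-2-hydroxy-1-[7-hydroxy-5-methoxy-2,2-dimethyl-8-(3-methylbut-2-en-1-yl)-2H-chromen-6-yl]-2-[4-(methoxymethoxy)phenyl]ethan-1-one | COc1c(C(=O)C(O)c2ccc(OCOC)cc2)c(O)c(CC=C(C)C)c2c1C=CC(C)(C)O2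
F4 | step 3 | [6-methoxy-2,4-bis(methoxymethoxy)-3-(3-methylbut-2-en-1-yl)phenyl]lithium | COCOc1cc(OC)c([Li])c(OCOC)c1CC=C(C)C
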